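At early times Wednesday's flask lost G far faster than it made L: at 2.00 h G stood at 45.8% and L at 5.8%, so 48.4% of the charge sat in an unread pool. Once G was gone, the pool was simply what L lacked.

| setting | Wednesday's | Monday's | flask |
|---|---|---|---|
| G | 0.050 M | 0.050 M | 0.050 M |
| J | 5.6 × 10⁻⁴ mol% | 5.6 × 10⁻⁴ mol% | 5.6 × 10⁻⁴ mol% |
| temperature | 37 °C | 43 °C | 37 °C |
| remark | the very flask that is asked about, followed so far | run made earlier |  |
| time |  |  | 40 h |

| run | time / h | L / % | G / % |
|---|---|---|---|
| Wednesday's | 2.00 | 5.8 | 45.8 |
| Wednesday's | 6.00 | 29.2 | 16.9 |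
| Wednesday's | 12.0 | 60.8 | 0 |
| Wednesday's | 15.0 | 66.6 | 0.2 |
| Wednesday's | 25.0 | 79.5 | 0 |
| Monday's | 2.00 | 6.5 | 46.1 |
| Monday's | 6.00 | 28.4 | 17.7 |
| Monday's | 12.0 | 53.8 | 0.4 |
| Monday's | 15.0 | 59.5 | 0.3 |
| Monday's | 25.0 | 68.9 | 0.1 |

(each reading ± 0.5 percentage points)

- G is a solid; its amount is given per volume of the solution
- L that was removed still counts
- at the start none of G is in solution
- additions bring no volume worth counting

- spring: at 40 h take out 90% of the L then present, then wait 40 h
- midnight: at 40 h add J, 100% of the amount charged, then wait 40 h
- winter: change nothing and wait 40 h more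

- L, in percent of the G first charged, at 40 h
- what to do for the largest gain in L; "none" if nothing gains more than 2 percentage points (spring / midnight / winter / none)
- L present, with what was taken out counted in, in percent of the G first charged, after midnight
- L present, with what was taken out counted in, in percent of the G first charged, after winter

From 15.0 h to 25.0 h I read the pool's pseudo-first-order constant in Wednesday's run as 0.0488 h⁻¹. That gave me two extreme flasks. If the constant held, L would reach 90.1% at 40 h; if J had stopped working at the last reading, L would stay at 79.5%.

The real flask had to lie between them. Monday's run, the same charge at 43 °C, matched Wednesday's at 6.00 h, but over the same late span its constant was 0.0264 h⁻¹, about half of Wednesday's. So I took half the constant from the last reading on and committed to 85.8%.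

For the choice, midnight's wait offers 80.0 h of catalyst-hours, meaning [J] in units of the first charge multiplied by the hours waited. Winter and spring offer 40 h at most, so I chose midnight.

The forecast said 88% and midnight, with 98.5% after midnight and 94.5% after winter, holding that “Monday's stall looks like enzyme death”.

The flask gave 84.4% at 40 h, and midnight led with 92.5% against 89.6% for winter, which put the forecast's midnight figure 6 percentage points high.

    J → Z (k = 0.00845 h⁻¹, Ea = 260 kJ mol⁻¹)
    X + J → L + J, rate k2*[X]^2.5*[J]/(1 + ([X]/Kh2)^2.5) (47.7 mM, k = 33400 M⁻²·⁵ s⁻¹, Ea = 16.0 kJ mol⁻¹)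
    G ⇌ X, rate k3*(cs3 - [X]) while solid is left; crystals form when [X] > cs3 (solubility = 30.0 mM, k = 1.01 h⁻¹)
    (constants at 37 °C)

Half of the dissolving of G was done by 1.66 h, but half of the step from X to L took until 8.10 h. At 40 h X still held 15.6%, with 71.3% of the catalyst live. Holding that live share, midnight's 80.0 h shrinks to 68.5 h of catalyst-hours. The neighbour with 1.4 × 10⁻⁴ mol% of J, its J down to 71.3% by 40 h, ran between 7.13 h and 10.0 h of catalyst-hours by then, a span Wednesday's run passed between 29.2% and 60.8%, and it stood at 56.4%.

(The data are calculated for an exercise.)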